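The route rests on disconnecting the cis-fused lactone at C6–C12 and C7–C11. A dichloroketene (2+2) cycloaddition to the C6=C7 double bond of a cycloheptene forges both bonds on one face in a single operation and closes a cyclobutanone that Baeyer–Villiger oxidation later expands to the γ-lactone; the step exploits the seven-membered-ring alkene flanked by the oxygenated C5 stereocentre, which directs the ketene to the opposite face and polarises the alkene. The precursor is a metathesis-derived cycloheptene carrying the C9 silyl ether, the C10 methyl, the C1 carbinol thioester and the C5 oxygen, O1 and O5 being tied back as a trans-fused acetonide.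

Key step: step 12

Remark on labels: ring carbons are C1, C5, C6, C7, C8, C9, C10; C2 is the acyl carbon on C1 (later the ketone, then C3=C4–C15); C11, C12 (C=O) and C13 (=CH2) are the lactone carbons; C14 is the methyl on C10; On is the oxygen on Cn; the β face carries O5, O9 and C2, the α face carries the lactone.

Remark on design: O1 and O5 are masked together as one ketal because ketal oxygens are poor nucleophiles toward the ketene and toward ZnCl2, the tied-back ring leaves the α face of C6=C7 open, and one mild acid step later frees both hydroxyls, of which only the secondary O5–H can be acylated.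

Assumption: the allylborane made from (−)-α-pinene is taken to be the enantiomer that adds to the Re face of aldehyde 6; if the sense is opposite, the reagent from (+)-α-pinene is used.

Step 1
Reactants: 1 (4S)-4-benzyl-3-propanoyl-1,3-oxazolidin-2-one; 2 tert-butyl bromoacetate
Product: 4 tert-butyl (3R)-4-[(4S)-4-benzyl-2-oxo-1,3-oxazolidin-3-yl]-3-methyl-4-oxobutanoate, via sodium enolate 3 (not isolated)
Conditions: NaN(SiMe3)2, THF, −78 °C; then 2, −78 → −20 °C
Reagents that add atoms: none
Why: Evans auxiliary alkylation, in which the chelated Z sodium enolate is alkylated on the face opposite the benzyl group, sets C10 and brings in C1 and C2.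

Step 2
Reactants: 4 imide ester
Product: 5 tert-butyl (3R)-4-hydroxy-3-methylbutanoate
Conditions: LiBH4, MeOH (1 equiv), THF, 0 °C
Reagents that add atoms: none
Why: Hydride reduction of the activated imide carbonyl (reductive auxiliary removal) is much faster than reduction of the tert-butyl ester, so C9 is released as the primary alcohol and C10 is untouched.

Step 3
Reactants: 5 hydroxy ester
Product: 6 tert-butyl (3R)-3-methyl-4-oxobutanoate
Conditions: 2,2,6,6-tetramethylpiperidin-1-oxyl (cat.), PhI(OAc)2, CH2Cl2, 20 °C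
Reagents that add atoms: none
Why: Oxoammonium (TEMPO) oxidation stops at the aldehyde under non-basic conditions, so the α-stereocentre C10 should not epimerise, and the aldehyde is used crude.

Step 4
Reactants: 6 aldehyde; 7 allylmagnesium bromide
Product: 9 tert-butyl (3R,4R)-4-hydroxy-3-methylhept-6-enoate, via allylborane 8 (not isolated)
Conditions: 7, (+)-B-methoxydiisopinocampheylborane, Et2O, −78 → 20 °C; then 6, −78 °C; then NaOH, H2O2, 0 °C
Reagents that add atoms: none
Why: Brown asymmetric allylboration through a closed chair transition state delivers the allyl group to the Re face of the aldehyde under control of the isopinocampheyl groups, which sets C9 syn to the C10 methyl (also the Felkin sense).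

Step 5
Reactants: 9 hydroxy ester
Product: 12 (3R,4R)-3-methyl-4-[(triisopropylsilyl)oxy]hept-6-enoic acid, via silyl ether ester 10 (not isolated), via trimethylsilyl ester 11 (not isolated)
Conditions: iPr3SiOTf, 2,6-lutidine, CH2Cl2, −78 → 0 °C; then Me3SiOTf, 0 → 20 °C; aqueous citric acid work-up
Reagents that add atoms: triisopropylsilyl trifluoromethanesulfonate, CC(C)[Si](C(C)C)(C(C)C)OS(=O)(=O)C(F)(F)F
Why: Silyl triflate silylation protects O9, and the second silyl triflate converts the tert-butyl ester into a silyl ester with loss of isobutene (Lewis acid ester cleavage) that hydrolyses on work-up, all without touching C9 or C10.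

Step 6
Reactants: 12 acid; 13 (4R)-4-benzyl-1,3-oxazolidin-2-one
Product: 15 (4R)-4-benzyl-3-[(3R,4R)-3-methyl-4-[(triisopropylsilyl)oxy]hept-6-enoyl]-1,3-oxazolidin-2-one, via mixed anhydride 14 (not isolated)
Conditions: tBuCOCl, Et3N, THF, −20 °C; then 13, LiCl, −20 → 20 °C
Reagents that add atoms: none
Why: N-acylation of the oxazolidinone by the mixed pivalic anhydride, which is attacked at its less hindered carbonyl, installs the auxiliary that will control C5 and involves no stereocentre.

Step 7
Reactants: 15 imide; 16 acrolein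
Product: 18 (4R)-4-benzyl-3-[(2R,3R,4R)-2-[(1S)-1-hydroxyprop-2-en-1-yl]-3-methyl-4-[(triisopropylsilyl)oxy]hept-6-enoyl]-1,3-oxazolidin-2-one, via boron enolate 17 (not isolated)
Conditions: Bu2BOTf, iPr2NEt, CH2Cl2, −78 → 0 °C; then 16, −78 → 0 °C; then pH 7 buffer, MeOH, H2O2
Reagents that add atoms: none
Why: Evans syn aldol reaction, in which the Z boron enolate adds to acrolein through a Zimmerman–Traxler chair on the face dictated by the (R)-benzyl auxiliary, fixes C5 as required (the C1 centre formed at the same time is erased in step 9).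

Step 8
Reactants: 18 aldol adduct
Product: 19 S-ethyl (2R,3R,4R)-2-[(1S)-1-hydroxyprop-2-en-1-yl]-3-methyl-4-[(triisopropylsilyl)oxy]hept-6-enethioate
Conditions: EtSH, n-BuLi, THF, 0 °C
Reagents that add atoms: ethanethiol, CCS
Why: Transacylation by lithium ethanethiolate at the exocyclic imide carbonyl releases the auxiliary and gives the thioester that later serves as the acyl donor, without disturbing C5.

Step 9
Reactants: 19 hydroxy thioester
Product: 21 S-ethyl (2S,3S,4R)-2-hydroxy-2-[(1S)-1-hydroxyprop-2-en-1-yl]-3-methyl-4-[(triisopropylsilyl)oxy]hept-6-enethioate, via dilithio dianion 20 (not isolated)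
Conditions: LiN(iPr)2 (2.3 equiv), THF, −78 → −40 °C; then trans-3-phenyl-2-(phenylsulfonyl)oxaziridine, −78 °C; aqueous NH4Cl
Reagents that add atoms: trans-3-phenyl-2-(phenylsulfonyl)oxaziridine, O=S(=O)(c1ccccc1)N1OC1c1ccccc1
Why: Fráter–Seebach-type enolate hydroxylation, in which the oxaziridine delivers oxygen to C1 of the chelated alkoxide–enolate dianion anti to the vinyl group on C5, which is also the face that the C10 stereocentre exposes by allylic strain, should give the tertiary alcohol with the required configuration.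

Step 10
Reactants: 21 diol thioester
Product: 22 S-ethyl (4S,5S)-5-ethenyl-2,2-dimethyl-4-[(2S,3R)-3-[(triisopropylsilyl)oxy]hex-5-en-2-yl]-1,3-dioxolane-4-carbothioate
Conditions: 2-methoxypropene, pyridinium p-toluenesulfonate (cat.), CH2Cl2, 0 → 20 °C
Reagents that add atoms: 2-methoxypropene, C=C(C)OC
Why: Acid-catalysed ketalisation of the 1,2-diol gives the dioxolane with the two alkene-bearing chains trans and changes no stereocentre.

Step 11
Reactants: 22 diene acetonide
Product: 23 S-ethyl (3aS,4S,5R,8aS)-2,2,4-trimethyl-5-[(triisopropylsilyl)oxy]-4,5,6,8a-tetrahydro-3aH-cyclohepta[d][1,3]dioxole-3a-carbothioate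
Conditions: second-generation Grubbs catalyst RuCl2(=CHPh)(PCy3)(H2IMes) (5 mol %), CH2Cl2, 0.005 M, 40 °C
Reagents that add atoms: none
Why: Ring-closing metathesis of the two terminal alkenes, helped by the quaternary C1 and the dioxolane, forms the cis C6=C7 bond of the seven-membered ring with loss of ethene and touches no stereocentre.

Step 12
Reactants: 23 cycloheptene; 24 trichloroacetyl chloride
Product: 26 cis-fused 11,11-dichlorocyclobutanone on C6–C7 of the cycloheptane, via dichloroketene 25 (not isolated)
Conditions: 24 (slow addition), Zn(Cu) couple, POCl3, Et2O, 35 °C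
Reagents that add atoms: none
Why: Dichloroketene, generated by zinc reduction of trichloroacetyl chloride, adds to C6=C7 in a concerted, asynchronous (2+2) cycloaddition in which the electrophilic central carbon C12 bonds ahead of C11; the closest known reaction is the dichloroketene cycloaddition to simple cycloalkenes such as cyclohexene and cycloheptene. The four-membered ring closes by the cycloaddition itself, with C6–C12 and C7–C11 formed suprafacially on the alkene, so the ring fusion must be cis. C6 and C7 are set together, and their sense is controlled by the allylic C5–O bond and by the β-oriented thioester and silyloxy groups, which leave only the α face open. The step needs facial selectivity (α) and regioselectivity (C12 to C6, C11 to C7): the inductively withdrawing O5 makes C7 the better site for the developing positive charge, and the bulky CCl2 end goes to the less hindered C7. Chemoselectivity should hold because C6=C7 is the only nucleophilic π bond, the ketal oxygens are poor nucleophiles, no free hydroxyl remains, and POCl3 ties up ZnCl2 so that ketal and silyl ether survive.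

Step 13
Reactants: 26 dichlorocyclobutanone
Product: 27 cis-fused cyclobutanone (C11 as CH2)
Conditions: Zn, NH4Cl, MeOH, 20 °C
Reagents that add atoms: none
Why: Zinc reduces the two α-chloro ketone C–Cl bonds through the zinc enolate (reductive dehalogenation), leaving thioester, ketal, silyl ether and ring fusion unchanged.

Step 14
Reactants: 27 cyclobutanone
Product: 28 cis-fused γ-lactone (O6–C12(=O)–C11H2–C7)
Conditions: mCPBA, NaHCO3, CH2Cl2, 0 °C
Reagents that add atoms: 3-chloroperoxybenzoic acid, O=C(OO)c1cccc(Cl)c1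
Why: Baeyer–Villiger oxidation of the strained cyclobutanone proceeds with migration of the secondary C6 in preference to the primary C11 and with retention, so O6 is inserted on the α face and the cis γ-lactone results.

Step 15
Reactants: 28 lactone; 29 N,N-dimethylmethyleneiminium iodide (Eschenmoser's salt)
Product: 33 α-methylene lactone (C11=C13H2), via lithium enolate 30 (not isolated), via Mannich base 31 (not isolated), via ammonium iodide 32 (not isolated)
Conditions: LiN(iPr)2, THF, −78 °C; then 29, −78 → 20 °C; then MeI, CH2Cl2, 20 °C; then aqueous NaHCO3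
Reagents that add atoms: none
Why: Mannich aminomethylation of the lactone enolate followed by quaternisation and elimination (α-methylenation) installs C13, and since only the lactone carries an enolisable α-hydrogen and C11 becomes trigonal, no stereocentre is at stake.

Step 16
Reactants: 33 acetonide
Product: 34 1,5-diol (O1–H tertiary, O5–H secondary)
Conditions: CF3CO2H/H2O (9:1), CH2Cl2, 0 °C
Reagents that add atoms: none
Why: Acid-catalysed ketal hydrolysis frees O1–H and O5–H, while the hindered secondary triisopropylsilyl ether, the lactone and the thioester should survive brief cold aqueous acid.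

Step 17
Reactants: 34 diol; 35 3-methylbutanoic anhydride
Product: 36 5-O-(3-methylbutanoyl) ester
Conditions: 35, 4-(dimethylamino)pyridine (cat.), pyridine, CH2Cl2, 0 → 20 °C
Reagents that add atoms: none
Why: Nucleophile-catalysed acyl transfer is selective for the secondary C5 hydroxyl because the tertiary C1 hydroxyl beside the thioester is too hindered to be acylated.

Step 18
Reactants: 36 thioester; 37 (Z)-prop-1-en-1-ylboronic acid
Product: 38 9-O-triisopropylsilyl ether of the target (Z enone)
Conditions: 37, Pd2(dba)3 (cat.), tri(2-furyl)phosphine, copper thiophene-2-carboxylate Cu(O2CC4H3S), THF, 50 °C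
Reagents that add atoms: none
Why: Liebeskind–Srogl cross-coupling, in which zerovalent palladium inserts into the C–S bond, the monovalent copper carboxylate takes up the thiolate and activates boron, and the alkenyl group is transferred with retention, should give the Z enone under neutral conditions that spare lactone, ester and free alcohol.

Step 19
Reactants: 38 silyl ether
Product: 39 target CNP0186412.2
Conditions: HF·pyridine, pyridine, THF, 0 → 20 °C
Reagents that add atoms: none
Why: Fluoride-driven desilylation in buffered, mildly acidic medium removes the silyl group from O9 and should leave the Z enone, the α-methylene lactone and the isovalerate intact.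

Compound list

1 | (4S)-4-benzyl-3-propanoyl-1,3-oxazolidin-2-one | CCC(=O)N1[C@@H](Cc2ccccc2)COC1=O | starting material
2 | tert-butyl bromoacetate | CC(C)(C)OC(=O)CBr | starting material
3 | sodium Z-enolate of 1 | C/C=C(\[O-])N1[C@@H](Cc2ccccc2)COC1=O.[Na+] | intermediate (not isolated)
4 | tert-butyl (3R)-4-[(4S)-4-benzyl-2-oxo-1,3-oxazolidin-3-yl]-3-methyl-4-oxobutanoate | CC(C)(C)OC(=O)C[C@@H](C)C(=O)N1[C@@H](Cc2ccccc2)COC1=O | intermediate
5 | tert-butyl (3R)-4-hydroxy-3-methylbutanoate | CC(C)(C)OC(=O)C[C@@H](C)CO | intermediate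
6 | tert-butyl (3R)-3-methyl-4-oxobutanoate | CC(C)(C)OC(=O)C[C@@H](C)C=O | intermediate
7 | allylmagnesium bromide | C=CC[Mg]Br | starting material
8 | B-allylbis(isopinocampheyl)borane derived from (−)-α-pinene | C=CCB([C@H]1C[C@H]2C[C@@H]([C@@H]1C)C2(C)C)[C@H]1C[C@H]2C[C@@H]([C@@H]1C)C2(C)C | intermediate (not isolated)
9 | tert-butyl (3R,4R)-4-hydroxy-3-methylhept-6-enoate | CC(C)(C)OC(=O)C[C@@H](C)[C@H](O)CC=C | intermediate
10 | tert-butyl (3R,4R)-3-methyl-4-[(triisopropylsilyl)oxy]hept-6-enoate | CC(C)(C)OC(=O)C[C@@H](C)[C@H](O[Si](C(C)C)(C(C)C)C(C)C)CC=C | intermediate (not isolated)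
11 | trimethylsilyl (3R,4R)-3-methyl-4-[(triisopropylsilyl)oxy]hept-6-enoate | C[Si](C)(C)OC(=O)C[C@@H](C)[C@H](O[Si](C(C)C)(C(C)C)C(C)C)CC=C | intermediate (not isolated)
12 | (3R,4R)-3-methyl-4-[(triisopropylsilyl)oxy]hept-6-enoic acid | OC(=O)C[C@@H](C)[C@H](O[Si](C(C)C)(C(C)C)C(C)C)CC=C | intermediate
13 | (4R)-4-benzyl-1,3-oxazolidin-2-one | O=C1N[C@H](Cc2ccccc2)CO1 | starting material
14 | mixed anhydride of 12 and pivalic acid | CC(C)(C)C(=O)OC(=O)C[C@@H](C)[C@H](O[Si](C(C)C)(C(C)C)C(C)C)CC=C | intermediate (not isolated)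
15 | (4R)-4-benzyl-3-[(3R,4R)-3-methyl-4-[(triisopropylsilyl)oxy]hept-6-enoyl]-1,3-oxazolidin-2-one | C=CC[C@@H](O[Si](C(C)C)(C(C)C)C(C)C)[C@H](C)CC(=O)N1[C@H](Cc2ccccc2)COC1=O | intermediate
16 | acrolein (prop-2-enal) | C=CC=O | starting material
17 | Z dibutylboron enolate of 15 | C=CC[C@@H](O[Si](C(C)C)(C(C)C)C(C)C)[C@H](C)/C=C(\OB(CCCC)CCCC)N1[C@H](Cc2ccccc2)COC1=O | intermediate (not isolated)
18 | (4R)-4-benzyl-3-[(2R,3R,4R)-2-[(1S)-1-hydroxyprop-2-en-1-yl]-3-methyl-4-[(triisopropylsilyl)oxy]hept-6-enoyl]-1,3-oxazolidin-2-one | C=CC[C@@H](O[Si](C(C)C)(C(C)C)C(C)C)[C@H](C)[C@@H](C(=O)N1[C@H](Cc2ccccc2)COC1=O)[C@H](C=C)O | intermediate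
19 | S-ethyl (2R,3R,4R)-2-[(1S)-1-hydroxyprop-2-en-1-yl]-3-methyl-4-[(triisopropylsilyl)oxy]hept-6-enethioate | C=CC[C@@H](O[Si](C(C)C)(C(C)C)C(C)C)[C@H](C)[C@@H](C(=O)SCC)[C@H](C=C)O | intermediate
20 | dilithium alkoxide–enolate of 19 (enolate oxygen cis to C5) | C=CC[C@@H](O[Si](C(C)C)(C(C)C)C(C)C)[C@H](C)/C(=C(\SCC)[O-])[C@H](C=C)[O-].[Li+].[Li+] | intermediate (not isolated)
21 | S-ethyl (2S,3S,4R)-2-hydroxy-2-[(1S)-1-hydroxyprop-2-en-1-yl]-3-methyl-4-[(triisopropylsilyl)oxy]hept-6-enethioate | C=CC[C@@H](O[Si](C(C)C)(C(C)C)C(C)C)[C@H](C)[C@@](O)(C(=O)SCC)[C@H](C=C)O | intermediate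
22 | S-ethyl (4S,5S)-5-ethenyl-2,2-dimethyl-4-[(2S,3R)-3-[(triisopropylsilyl)oxy]hex-5-en-2-yl]-1,3-dioxolane-4-carbothioate | C=CC[C@@H](O[Si](C(C)C)(C(C)C)C(C)C)[C@H](C)[C@@](O1)(C(=O)SCC)[C@H](C=C)OC1(C)C | intermediate
23 | S-ethyl (3aS,4S,5R,8aS)-2,2,4-trimethyl-5-[(triisopropylsilyl)oxy]-4,5,6,8a-tetrahydro-3aH-cyclohepta[d][1,3]dioxole-3a-carbothioate (cycloheptene with C6=C7, trans-fused O1/O5 acetonide, O9 silyl ether, C1 thioester; key-step precursor) | C1=CC[C@@H](O[Si](C(C)C)(C(C)C)C(C)C)[C@H](C)[C@@](O2)(C(=O)SCC)[C@H]1OC2(C)C | intermediate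
24 | trichloroacetyl chloride | ClC(=O)C(Cl)(Cl)Cl | starting material
25 | dichloroketene | ClC(Cl)=C=O | intermediate (not isolated)
26 | cycloadduct of 23: cyclobutanone cis-fused at C6–C7 with C12(=O) on C6 and CCl2 (C11) on C7, both new bonds α and anti to O5 (1S,5S,6R,7R,9R,10S); acetonide, silyl ether and thioester as in 23 | ClC1(Cl)C(=O)[C@@H]2[C@H]1C[C@@H](O[Si](C(C)C)(C(C)C)C(C)C)[C@H](C)[C@@](O3)(C(=O)SCC)[C@H]2OC3(C)C | intermediate
27 | dechlorinated cis-fused cyclobutanone (C11 = CH2; 1S,5S,6R,7S,9R,10S), otherwise as 26 | C1C(=O)[C@@H]2[C@H]1C[C@@H](O[Si](C(C)C)(C(C)C)C(C)C)[C@H](C)[C@@](O3)(C(=O)SCC)[C@H]2OC3(C)C | intermediate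
28 | cis-fused γ-lactone (O6–C12(=O)–C11H2–C7, O6 and C11 α; 1S,5S,6R,7S,9R,10S) with acetonide, silyl ether and thioester as in 23 | C1C(=O)O[C@@H]2[C@H]1C[C@@H](O[Si](C(C)C)(C(C)C)C(C)C)[C@H](C)[C@@](O3)(C(=O)SCC)[C@H]2OC3(C)C | intermediate
29 | N,N-dimethylmethyleneiminium iodide (Eschenmoser's salt) | C=[N+](C)C.[I-] | starting material
30 | lithium enolate of lactone 28 | C1=C([O-])O[C@@H]2[C@H]1C[C@@H](O[Si](C(C)C)(C(C)C)C(C)C)[C@H](C)[C@@](O3)(C(=O)SCC)[C@H]2OC3(C)C.[Li+] | intermediate (not isolated)
31 | 11-(dimethylaminomethyl) lactone (C11 configuration immaterial) | CN(C)CC1C(=O)O[C@@H]2[C@H]1C[C@@H](O[Si](C(C)C)(C(C)C)C(C)C)[C@H](C)[C@@](O3)(C(=O)SCC)[C@H]2OC3(C)C | intermediate (not isolated)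
32 | 11-(trimethylammoniomethyl) lactone iodide | C[N+](C)(C)CC1C(=O)O[C@@H]2[C@H]1C[C@@H](O[Si](C(C)C)(C(C)C)C(C)C)[C@H](C)[C@@](O3)(C(=O)SCC)[C@H]2OC3(C)C.[I-] | intermediate (not isolated)
33 | α-methylene lactone (C11=C13H2), otherwise as 28 | C=C1C(=O)O[C@@H]2[C@H]1C[C@@H](O[Si](C(C)C)(C(C)C)C(C)C)[C@H](C)[C@@](O3)(C(=O)SCC)[C@H]2OC3(C)C | intermediate
34 | 1,5-diol: α-methylene lactone with free O1–H (tertiary, α) and O5–H (secondary, β), O9 silyl ether, C1 S-ethyl thioester | C=C1C(=O)O[C@@H]2[C@H]1C[C@@H](O[Si](C(C)C)(C(C)C)C(C)C)[C@H](C)[C@@](O)(C(=O)SCC)[C@H]2O | intermediate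
35 | 3-methylbutanoic (isovaleric) anhydride | CC(C)CC(=O)OC(=O)CC(C)C | starting material
36 | 5-O-(3-methylbutanoyl) ester of 34 | C=C1C(=O)O[C@@H]2[C@H]1C[C@@H](O[Si](C(C)C)(C(C)C)C(C)C)[C@H](C)[C@@](O)(C(=O)SCC)[C@H]2OC(=O)CC(C)C | intermediate
37 | (Z)-prop-1-en-1-ylboronic acid | C/C=C\B(O)O | starting material
38 | 9-O-triisopropylsilyl ether of the target (C1 bears the (Z)-but-2-enoyl group) | C=C1C(=O)O[C@@H]2[C@H]1C[C@@H](O[Si](C(C)C)(C(C)C)C(C)C)[C@H](C)[C@@](O)(C(=O)/C=C\C)[C@H]2OC(=O)CC(C)C | intermediate
39 | CNP0186412.2 (1S,5S,6R,7S,9R,10S) | C=C1C(=O)O[C@@H]2[C@H]1C[C@@H](O)[C@H](C)[C@@](O)(C(=O)/C=C\C)[C@H]2OC(=O)CC(C)C | target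

Total step count: 19. Longest linear sequence: 19 steps (1 to 39).

Steps most likely to fail

Step 12. The cycloaddition may be sluggish at a hindered, inductively deactivated cis-disubstituted alkene, so that ketene oligomerisation takes over, and regio- or facial control may erode. The fallback sets out from 23: the keteniminium salt made from N,N-dimethylacetamide, Tf2O and 2,4,6-collidine in 1,2-dichloroethane at 80 °C, a more electrophilic two-carbon partner, adds to C6=C7 in a stepwise cationic (2+2) cycloaddition of the same regiochemical sense to give the cyclobutaniminium triflate F1. Hydrolysis of F1 with aqueous NaHCO3 gives the chlorine-free cyclobutanone, and the route is rejoined at 27, so step 13 is not needed.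

Step 9. Deprotonation at the hindered C1–H may be slow, the lithium aldolate may close to a β-lactone or undergo retro-aldol cleavage before the dianion forms, and facial control may be incomplete. The fallback sets out from 18 and replaces the open-chain dianion by a cyclic acetal template. LiOH/H2O2 in THF/H2O removes the auxiliary to give the β-hydroxy acid F2. Acetalisation with pivalaldehyde (TsOH cat., CH2Cl2, molecular sieves) gives the cis-2-tert-butyl-1,3-dioxan-4-one F3. Its lithium enolate (LiN(iPr)2, THF, −78 °C) is hydroxylated by the same oxaziridine on the face trans to the vinyl and tert-butyl groups to give the 5-hydroxy dioxanone F4. Opening of the acylal with Me2AlSEt (from AlMe3 and EtSH, CH2Cl2, 0 °C) releases pivalaldehyde and gives the diol thioester, where the route is rejoined at 21.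

Step 18. Coupling at the α-quaternary thioester may be slow, the alkenylboronic acid may protodeboronate, and the Z enone may isomerise to E under the palladium/copper conditions. The fallback sets out from 36: palladium/copper-catalysed coupling of the thioester with propyne (PdCl2(dppf), CuI, tri(2-furyl)phosphine, Et3N, DMF, 50 °C) gives the ynone F5. Semihydrogenation of F5 over Pd/CaCO3 poisoned with Pb(OAc)2 and quinoline (H2, EtOAc, 0 °C), stopped after one equivalent, builds the Z geometry by syn addition, and the route is rejoined at 38.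

Further compounds
F1 | step 12 | cyclobutaniminium triflate (C12=N+Me2 on C6, C11H2 on C7, cis-fused, α) | C1C(=[N+](C)C)[C@@H]2[C@H]1C[C@@H](O[Si](C(C)C)(C(C)C)C(C)C)[C@H](C)[C@@](O3)(C(=O)SCC)[C@H]2OC3(C)C.[O-]S(=O)(=O)C(F)(F)F
F2 | step 9 | (2R,3R,4R)-2-[(1S)-1-hydroxyprop-2-en-1-yl]-3-methyl-4-[(triisopropylsilyl)oxy]hept-6-enoic acid | C=CC[C@@H](O[Si](C(C)C)(C(C)C)C(C)C)[C@H](C)[C@@H](C(=O)O)[C@H](C=C)O
F3 | step 9 | cis-2-tert-butyl-6-ethenyl-1,3-dioxan-4-one carrying the C10 side chain at position 5, cis to the vinyl group | O=C1[C@H]([C@@H](C)[C@H](O[Si](C(C)C)(C(C)C)C(C)C)CC=C)[C@H](C=C)O[C@H](C(C)(C)C)O1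
F4 | step 9 | 5-hydroxy derivative of F3 (hydroxyl trans to vinyl and tert-butyl) | O=C1[C@](O)([C@@H](C)[C@H](O[Si](C(C)C)(C(C)C)C(C)C)CC=C)[C@H](C=C)O[C@H](C(C)(C)C)O1
F5 | step 18 | but-2-ynoyl ketone (ynone) corresponding to 38 | C=C1C(=O)O[C@@H]2[C@H]1C[C@@H](O[Si](C(C)C)(C(C)C)C(C)C)[C@H](C)[C@@](O)(C(=O)C#CC)[C@H]2OC(=O)CC(C)C
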